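The earlier runs and the new flask stem from a simulated flask on assumed constants; noise was put on by code.

The time of reading, 15 min, lies late in the grey run, which reads 13% at 8.00 min, 15% then and 15% at 20.0 min; with a scatter of 1.5 percentage points these readings show a slowing, not a stop. So I compare the late readings of the two runs.

| setting | grey | red | flask |
|---|---|---|---|
| substrate | 0.14 M | 0.22 M | 0.10 M |
| gas phase | 4.3 mM (held) | 4.3 mM (held) | 4.3 mM (held) |
| remark | run made earlier | run made earlier |  |
| time |  |  | 15 min |

- grey (time / min: target / %): 2.50: 3; 5.00: 9; 8.00: 13; 10.0: 14; 12.0: 12; 15.0: 15; 20.0: 15
- red (time / min: target / %): 2.50: 2; 5.00: 7; 8.00: 7; 10.0: 12; 12.0: 12; 15.0: 9; 20.0: 13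

(each reading ± 1.5 percentage points)

1. amount of target at 15 min, in percent of the substrate charged
2. concentration of dissolved gas in solution at 15 min, in percent of saturation

- the numbers in the tables scatter with a standard deviation of 1.5 percentage points
- at the start none of the gas phase is in solution

The mean of the last 4 readings is 14.0% in the grey run and 11.5% in the red run, so the percentage is lower at the larger charge. I fold this into one number, the late-reading exponent 0.435: the logarithm of the ratio of these means over the logarithm of the ratio of the charges, taken the other way up. At 0 the percentage ignores the charge; at 1 the absolute amount of target does. This value is a reading, with the scatter of 1.5 points in it, and it lies between those two cases.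

Scaling the grey mean to 0.10 M, I expect 16.2%. One number is not enough, though: it contains no c(dissolved gas), so I give no figure for that.

The forecast says 17% and 95%, a little above me on target: “The plateau lies between constant percent”.

    substrate + dissolved gas → target (k = 0.260 M⁻¹ s⁻¹)
    target ⇌ isomer of the product (K = 0.826, k = 7.04 × 10⁻⁴ s⁻¹)
    substrate → side product (k = 0.00156 s⁻¹)
    gas phase ⇌ dissolved gas, rate k4*(csat - [dissolved gas]) (kL = 0.0163 s⁻¹)

The flask gives 17.5% and 80.2%, so the exponent falls 1.3 points short and the forecast stands 15 points too high on the gas. For the neighbour flask at 0.025 M, the exponent gives 29.6%, more than its simulated 22.9%. In the asked flask at 4.31 min, substrate passes into side product 2.8 times as fast as into target. Its half-life by the side route alone is 7.4 min, shorter than the 21 min by the gas route at that moment and the 13 min by that route at 15.0 min.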